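**Assumptions.** (a) Polycyclic intermediates are named with eunicellane/asbestinin atom numbers: ring carbons C1–C14, ether bridge C2–O–C9, carbinol C3, alkene C6=C7, cyclohexane C1/C10–C14, and C15/C16 on C14. The SMILES strings are definitive. (b) Only compounds that put non-hydrogen atoms into a product are numbered; catalysts, bases, hydride sources, radical mediators and solvents are not.

## Retrosynthetic overview

1. Oxepane last: C16–O bond by displacement of a primary triflate by the C3 tertiary OH; C15 from hydroboration of a C14 isopropenyl group; C11 ester from a C11 ketone.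
2. Cyclohexane by Diels–Alder of a C1=C10–C11(OEt)=C12(Me) diene with methyl vinyl ketone (sets C1 and C12; C14 by epimerisation; C10 on enol ether hydrolysis); C3 by MeMgCl addition.
3. THF and oxonene formed together by a new Au-catalysed alkyne oxidation / oxonium ylide / [2,3] ring expansion of a 2-propargyl-6-isopropenyl oxane, followed by convergence of the alkene to Z.
4. Oxane by SmI2 ketyl–β-alkoxyacrylate cyclisation; the controlling stereocentre comes from CBS reduction of an isopropenyl ketone.
5. Ring order: oxane (temporary) → THF + oxonene (one step) → cyclohexane → oxepane.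

## Route

**Step 1**
Reactants: 1 methyl 4,4-dimethoxybutanoate; 2 N,O-dimethylhydroxylamine hydrochloride
Product: 3 N-methoxy-4,4-dimethoxy-N-methylbutanamide
Conditions: i-PrMgCl, THF, −20 °C
Reagents that add atoms: N,O-dimethylhydroxylamine hydrochloride, CNOC.Cl
Why: Weinreb amide formation by aminolysis of the ester with the magnesium amide; the dimethyl acetal is inert to base.

**Step 2**
Reactants: 3; 4 isopropenylmagnesium bromide
Product: 5 6,6-dimethoxy-2-methylhex-1-en-3-one
Conditions: THF, −20 → 0 °C; cold aq. NH4Cl quench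
Reagents that add atoms: isopropenylmagnesium bromide, CC(=C)[Mg]Br
Why: Grignard addition to a Weinreb amide stops at the ketone because the chelated tetrahedral intermediate survives until work-up.

**Step 3**
Reactants: 5
Product: 6 (S)-6,6-dimethoxy-2-methylhex-1-en-3-ol
Conditions: (R)-Me-CBS (20 mol %), catecholborane, PhMe, −78 °C
Reagents that add atoms: none
Why: Corey–Bakshi–Shibata reduction with the isopropenyl group as the large substituent gives the (S)-carbinol with the (R)-catalyst, and this centre (future C6) relays to every later stereocentre.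

**Step 4**
Reactants: 6; 7 ethyl propiolate
Product: 8 ethyl (2E)-3-{[(3S)-6,6-dimethoxy-2-methylhex-1-en-3-yl]oxy}prop-2-enoate
Conditions: N-methylmorpholine, CH2Cl2, rt
Reagents that add atoms: ethyl propiolate, C#CC(=O)OCC
Why: Amine-catalysed oxa-Michael addition of the alcohol to the ynoate gives the E-β-alkoxyacrylate without touching the carbinol stereocentre.

**Step 5**
Reactants: 8; 9 water
Product: 10 ethyl (2E)-3-{[(3S)-2-methyl-6-oxohex-1-en-3-yl]oxy}prop-2-enoate
Conditions: 1 M aq. HCl, THF, 0 °C → rt
Reagents that add atoms: water, O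
Why: Acid-catalysed acetal hydrolysis releases the aldehyde, while the vinylogous carbonate is much less basic than the acetal and survives.

**Step 6**
Reactants: 10
Product: 11 ethyl 2-[(2S,3R,6S)-3-hydroxy-6-(prop-1-en-2-yl)oxan-2-yl]acetate
Conditions: SmI2 (3 equiv), MeOH, THF, 0 °C
Reagents that add atoms: none
Why: SmI2 ketyl–olefin reductive cyclisation (6-exo onto the β-alkoxyacrylate) through a chair transition state with equatorial isopropenyl and Sm-chelated ketyl/ester gives the 2,6-cis-2,3-trans oxane, which sets C2 and the temporary C3 centre from C6.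

**Step 7**
Reactants: 11; 12 tert-butyldimethylsilyl chloride
Product: 13 ethyl 2-[(2S,3R,6S)-3-(tert-butyldimethylsilyloxy)-6-(prop-1-en-2-yl)oxan-2-yl]acetate
Conditions: imidazole, DMF, rt
Reagents that add atoms: TBSCl, CC(C)(C)[Si](C)(C)Cl
Why: Standard silylation of the secondary alcohol, giving a group that is stable to all steps up to step 18.

**Step 8**
Reactants: 13
Product: 14 2-[(2S,3R,6S)-3-(tert-butyldimethylsilyloxy)-6-(prop-1-en-2-yl)oxan-2-yl]acetaldehyde
Conditions: DIBAL-H (1.05 equiv), CH2Cl2, −78 °C
Reagents that add atoms: none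
Why: Low-temperature DIBAL partial reduction of the ester stops at the aldehyde through the stable aluminium hemiacetal.

**Step 9**
Reactants: 14; 15 dimethyl (1-diazo-2-oxopropyl)phosphonate (Ohira–Bestmann reagent)
Product: 16 tert-butyldimethyl{[(2S,3R,6S)-6-(prop-1-en-2-yl)-2-(prop-2-yn-1-yl)oxan-3-yl]oxy}silane
Conditions: K2CO3, MeOH, 0 °C → rt
Reagents that add atoms: Ohira–Bestmann reagent, CC(=O)C(=[N+]=[N-])P(=O)(OC)OC
Why: Seyferth–Gilbert homologation (Ohira–Bestmann variant) converts the aldehyde to the terminal alkyne under mild base, and the 2,6-cis oxane is the thermodynamic isomer so C2 is safe.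

**Step 10 (proposed new transformation)**
Reactants: 16; 17 8-methylquinoline N-oxide
Product: 18 (1S,2R,8S)-2-(tert-butyldimethylsilyloxy)-6-methyl-11-oxabicyclo[6.2.1]undec-5-en-9-one (eunicellane C2 S, C3 R, C9 S), obtained as a mixture of 5Z and 5E alkene isomers (Z expected major) and carried forward as the mixture
Conditions: (JohnPhos)AuNTf2 (5 mol %), 17 (1.3 equiv, syringe pump 4 h), 4 Å MS, DCE (0.02 M), rt
Reagents that add atoms: 8-methylquinoline N-oxide, Cc1cccc2ccc[n+]([O-])c12
Why: Proposed new method: Au(I) activates the terminal alkyne, the N-oxide adds to the internal carbon and N–O cleavage gives the α-oxo gold carbene (the diazo-free equivalent of a diazoketone carbenoid), the oxane oxygen traps it as a five-membered oxonium ylide/gold enolate, and a [2,3]-sigmatropic shift through the C6 isopropenyl group breaks C6–O and forms C8–C9, so the THF ring, the nine-membered ring, the C6=C7 alkene and C9 (necessarily cis to C2 across the bridge) form in one step, with only the alkene geometry left uncontrolled; the closest known reactions are Cu/Rh diazoketone oxonium-ylide [2,3] ring expansions and Au-catalysed alkyne-oxidation/oxonium-ylide [2,3] shifts of acyclic homopropargyl allyl ethers, which to my knowledge have not been used for a three-atom ring expansion of a cyclic ether to a bridged oxonene.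

**Step 11**
Reactants: 18 (5Z/5E mixture)
Product: 19 (1S,2R,5Z,8S)-2-(tert-butyldimethylsilyloxy)-6-methyl-11-oxabicyclo[6.2.1]undec-5-en-9-one (single Z isomer)
Conditions: EtSH, AIBN, PhH, 80 °C
Reagents that add atoms: none
Why: Reversible thiyl-radical addition–elimination isomerises the strained E-oxonene component to the more stable Z isomer, so the mixture converges on 19; no other alkene is present at this stage and the three stereocentres are untouched.

**Step 12**
Reactants: 19; 20 N-phenylbis(trifluoromethanesulfonimide)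
Product: 21 (1S,2R,5Z,8S)-2-(tert-butyldimethylsilyloxy)-6-methyl-11-oxabicyclo[6.2.1]undeca-5,9-dien-9-yl trifluoromethanesulfonate (C1=C10 enol triflate)
Conditions: NaHMDS, THF, −78 °C; then 20
Reagents that add atoms: PhNTf2, O=S(=O)(N(c1ccccc1)S(=O)(=O)C(F)(F)F)C(F)(F)F
Why: Kinetic enolisation occurs at the C1 methylene rather than the bridgehead α-alkoxy C9–H, and O-sulfonylation traps the enolate before β-alkoxide elimination can occur.

**Step 13**
Reactants: 22 ethoxyethyne; 23 iodomethane
Product: 24 1-ethoxyprop-1-yne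
Conditions: n-BuLi, THF, −78 °C; then MeI, −78 → 0 °C
Reagents that add atoms: iodomethane, CI
Why: Alkylation of the lithium acetylide of the ynol ether.

**Step 14**
Reactants: 24; 25 tributyltin hydride
Product: 26 tributyl[(1E)-1-ethoxyprop-1-en-1-yl]stannane (CH3 cis to OEt)
Conditions: Pd(PPh3)4 (2 mol %), THF, 0 °C → rt
Reagents that add atoms: tributyltin hydride, CCCC[SnH](CCCC)CCCC
Why: Pd(0)-catalysed hydrostannation of an ynol ether is a syn addition that places tin on the oxygen-bearing carbon, so the methyl ends up cis to OEt.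

**Step 15**
Reactants: 21; 26
Product: 27 tert-butyl({(1S,2R,5Z,8S)-9-[(1Z)-1-ethoxyprop-1-en-1-yl]-6-methyl-11-oxabicyclo[6.2.1]undeca-5,9-dien-2-yl}oxy)dimethylsilane (diene C1=C10–C11(OEt)=C12H–CH3)
Conditions: Pd(PPh3)4 (10 mol %), CuCl, LiCl, DMSO, 60 °C; Et3N-deactivated silica
Reagents that add atoms: stannane 26, CCCC[Sn](CCCC)(CCCC)/C(OCC)=C/C
Why: Stille coupling of the enol triflate (Cu/LiCl-accelerated for a hindered stannane) proceeds with retention of the alkenyl geometry and installs C11 and C12.

**Step 16**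
Reactants: 27; 28 methyl vinyl ketone
Product: 29 tricyclic ketone, (1S,2S,3R,9S,12R,14R)-14-acetyl-11-ethoxy-12-methyl-3-(tert-butyldimethylsilyloxy) with the C10=C11 enol ether and Z-C6=C7 (12-Me cis to C2, acetyl trans to C2 on the new ring)
Conditions: 28 (5 equiv), BHT, PhMe, 90 °C; then K2CO3, MeOH, rt
Reagents that add atoms: methyl vinyl ketone, CC(=O)C=C
Why: Diels–Alder cycloaddition with "para" regiochemistry directed by the 2-ethoxy group occurs on the diene face opposite the oxonene bridge (sets C1), suprafacial addition puts the "outside" C12 methyl cis to C2 (sets C12), and base epimerisation converges the endo/exo mixture to the equatorial acetyl trans to C2 (sets C14).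

**Step 17**
Reactants: 29; 30 methyltriphenylphosphonium bromide
Product: 31 (1S,2S,3R,9S,12R,14R)-11-ethoxy-12-methyl-14-(prop-1-en-2-yl)-3-(tert-butyldimethylsilyloxy) tricyclic enol ether
Conditions: KOt-Bu, THF, 0 °C → rt
Reagents that add atoms: methyltriphenylphosphonium bromide, C[P+](c1ccccc1)(c1ccccc1)c1ccccc1.[Br-]
Why: Wittig methylenation of the methyl ketone, whose C14 is already the thermodynamic epimer so the basic ylide cannot erode it.

**Step 18**
Reactants: 31
Product: 32 the corresponding C3 secondary alcohol (3R)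
Conditions: TBAF, THF, rt → 45 °C
Reagents that add atoms: none
Why: Fluoride desilylation under basic conditions leaves the acid-labile enol ether intact.

**Step 19**
Reactants: 32
Product: 33 C3 ketone (1S,2S,9S,12R,14R)
Conditions: Dess–Martin periodinane, pyridine, CH2Cl2, 0 °C → rt
Reagents that add atoms: none
Why: Pyridine-buffered Dess–Martin oxidation of the hindered secondary alcohol protects the enol ether from adventitious acid.

**Step 20**
Reactants: 33; 34 methylmagnesium chloride
Product: 35 tertiary alcohol (1S,2S,3S,9S,12R,14R)-11-ethoxy-3,12-dimethyl-14-(prop-1-en-2-yl) tricyclic enol ether, 3-OH cis to C1 across C2–C3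
Conditions: MeMgCl, THF, −78 → 0 °C
Reagents that add atoms: methylmagnesium chloride, C[Mg]Cl
Why: Grignard 1,2-addition from the peripheral face of the rigid bicyclic oxonenone (Felkin-type, anti to the C2–O bond) gives the 3S tertiary alcohol, as in related eunicellane ring systems.

**Step 21**
Reactants: 35; 9 water
Product: 36 C11 ketone (1S,2S,3S,9S,10R,12R,14R), cis-fused at C1/C10
Conditions: 0.5 M aq. HCl, THF, 0 °C, short reaction time
Reagents that add atoms: water, O
Why: Enol ether hydrolysis by C10 protonation and fast hydration of the oxocarbenium ion gives the strongly preferred cis-fused ketone (sets C10), and the cold, dilute, brief conditions avoid enolisation so C12 is preserved.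

**Step 22**
Reactants: 36
Product: 37 C11 alcohol (1S,2S,3S,9S,10S,11R,12R,14R; C10 descriptor changes by CIP priority only), OH cis to both the C12 methyl and the C10–C9 bond
Conditions: L-Selectride, THF, −78 °C
Reagents that add atoms: none
Why: Bulky-hydride reduction delivers hydride to the face opposite the two cis α-substituents (C9 and 12-Me), giving the all-cis alcohol and fixing C12 against later epimerisation (sets C11).

**Step 23**
Reactants: 37; 38 butanoic anhydride
Product: 39 C11 butanoate (1S,2S,3S,9S,10R,11R,12R,14R), tertiary C3–OH free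
Conditions: DMAP (1 equiv), Et3N, CH2Cl2, rt
Reagents that add atoms: butanoic anhydride, CCCC(=O)OC(=O)CCC
Why: DMAP-catalysed acyl transfer esterifies the secondary alcohol, while the tertiary medium-ring alcohol does not react under these conditions.

**Step 24**
Reactants: 39; 40 hydrogen peroxide
Product: 41 primary alcohol (1S,2S,3S,9S,10R,11R,12R,14S,15R), with C14 bearing CH(CH3)CH2OH
Conditions: 9-BBN (3 equiv), THF, 0 °C → rt; then 30 % H2O2, aq. NaOAc, 0 °C
Reagents that add atoms: hydrogen peroxide, OO (9-BBN contributes only H)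
Why: Hydroboration–oxidation with 9-BBN is selective for the 1,1-disubstituted alkene over the trisubstituted C6=C7, and with C14–H eclipsing the alkene the borane approaches anti to the bulky C1 branch to give 15R; the buffered oxidation spares the butanoate.

**Step 25**
Reactants: 41
Product: 42 4-deoxyasbestinin C
Conditions: Tf2O (1.05 equiv), 2,6-lutidine, CH2Cl2, −78 → 0 °C
Reagents that add atoms: none
Why: Selective triflation of the primary alcohol followed by intramolecular Williamson-type SN2 displacement by the C3 tertiary hydroxyl closes the oxepane (C16–O) without touching any stereocentre.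

## Compound list

1 | methyl 4,4-dimethoxybutanoate | COC(OC)CCC(=O)OC | starting material
2 | N,O-dimethylhydroxylamine hydrochloride | CNOC.Cl | starting material
3 | N-methoxy-4,4-dimethoxy-N-methylbutanamide | COC(OC)CCC(=O)N(C)OC | intermediate
4 | isopropenylmagnesium bromide | CC(=C)[Mg]Br | starting material
5 | 6,6-dimethoxy-2-methylhex-1-en-3-one | C=C(C)C(=O)CCC(OC)OC | intermediate
6 | (S)-6,6-dimethoxy-2-methylhex-1-en-3-ol | C=C(C)[C@@H](O)CCC(OC)OC | intermediate
7 | ethyl propiolate | C#CC(=O)OCC | starting material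
8 | ethyl (2E)-3-{[(3S)-6,6-dimethoxy-2-methylhex-1-en-3-yl]oxy}prop-2-enoate | C=C(C)[C@H](CCC(OC)OC)O/C=C/C(=O)OCC | intermediate
9 | water | O | starting material
10 | ethyl (2E)-3-{[(3S)-2-methyl-6-oxohex-1-en-3-yl]oxy}prop-2-enoate | C=C(C)[C@H](CCC=O)O/C=C/C(=O)OCC | intermediate
11 | ethyl 2-[(2S,3R,6S)-3-hydroxy-6-(prop-1-en-2-yl)oxan-2-yl]acetate | O[C@@H]1CC[C@@H](C(C)=C)O[C@H]1CC(=O)OCC | intermediate
12 | tert-butyldimethylsilyl chloride | CC(C)(C)[Si](C)(C)Cl | starting material
13 | ethyl 2-[(2S,3R,6S)-3-(TBSO)-6-(prop-1-en-2-yl)oxan-2-yl]acetate | CC(C)(C)[Si](C)(C)O[C@@H]1CC[C@@H](C(C)=C)O[C@H]1CC(=O)OCC | intermediate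
14 | 2-[(2S,3R,6S)-3-(TBSO)-6-(prop-1-en-2-yl)oxan-2-yl]acetaldehyde | CC(C)(C)[Si](C)(C)O[C@@H]1CC[C@@H](C(C)=C)O[C@H]1CC=O | intermediate
15 | dimethyl (1-diazo-2-oxopropyl)phosphonate | CC(=O)C(=[N+]=[N-])P(=O)(OC)OC | starting material
16 | tert-butyldimethyl{[(2S,3R,6S)-6-(prop-1-en-2-yl)-2-(prop-2-yn-1-yl)oxan-3-yl]oxy}silane | CC(C)(C)[Si](C)(C)O[C@@H]1CC[C@@H](C(C)=C)O[C@H]1CC#C | intermediate
17 | 8-methylquinoline N-oxide | Cc1cccc2ccc[n+]([O-])c12 | starting material
18 | (1S,2R,8S)-2-(TBSO)-6-methyl-11-oxabicyclo[6.2.1]undec-5-en-9-one, 5Z/5E mixture (alkene geometry not yet fixed) | CC(C)(C)[Si](C)(C)O[C@@H]1CCC=C(C)C[C@@H]2O[C@H]1CC2=O | intermediate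
19 | (1S,2R,5Z,8S)-2-(TBSO)-6-methyl-11-oxabicyclo[6.2.1]undec-5-en-9-one | CC(C)(C)[Si](C)(C)O[C@@H]1CC/C=C(/C)C[C@@H]2O[C@H]1CC2=O | intermediate
20 | N-phenylbis(trifluoromethanesulfonimide) | O=S(=O)(N(c1ccccc1)S(=O)(=O)C(F)(F)F)C(F)(F)F | starting material
21 | (1S,2R,5Z,8S)-2-(TBSO)-6-methyl-11-oxabicyclo[6.2.1]undeca-5,9-dien-9-yl triflate | CC(C)(C)[Si](C)(C)O[C@@H]1CC/C=C(/C)C[C@@H]2O[C@H]1C=C2OS(=O)(=O)C(F)(F)F | intermediate
22 | ethoxyethyne | C#COCC | starting material
23 | iodomethane | CI | starting material
24 | 1-ethoxyprop-1-yne | CC#COCC | intermediate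
25 | tributyltin hydride | CCCC[SnH](CCCC)CCCC | starting material
26 | tributyl[(1E)-1-ethoxyprop-1-en-1-yl]stannane | CCCC[Sn](CCCC)(CCCC)/C(OCC)=C/C | intermediate
27 | diene: 9-[(1Z)-1-ethoxyprop-1-en-1-yl] derivative of the (1S,2R,5Z,8S)-2-(TBSO)-6-methyl-11-oxabicyclo[6.2.1]undeca-5,9-diene | CC(C)(C)[Si](C)(C)O[C@@H]1CC/C=C(/C)C[C@@H]2O[C@H]1C=C2/C(OCC)=C/C | intermediate
28 | methyl vinyl ketone | CC(=O)C=C | starting material
29 | (1S,2S,3R,9S,12R,14R)-14-acetyl-11-ethoxy-12-methyl-3-(TBSO) tricyclic enol ether | CC(C)(C)[Si](C)(C)O[C@@H]1CC/C=C(/C)C[C@@H]2O[C@H]1[C@H]3[C@H](C(C)=O)C[C@@H](C)C(OCC)=C23 | intermediate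
30 | methyltriphenylphosphonium bromide | C[P+](c1ccccc1)(c1ccccc1)c1ccccc1.[Br-] | starting material
31 | (1S,2S,3R,9S,12R,14R)-11-ethoxy-12-methyl-14-isopropenyl-3-(TBSO) tricyclic enol ether | CC(C)(C)[Si](C)(C)O[C@@H]1CC/C=C(/C)C[C@@H]2O[C@H]1[C@H]3[C@H](C(C)=C)C[C@@H](C)C(OCC)=C23 | intermediate
32 | C3 secondary alcohol of 31 (3R) | O[C@@H]1CC/C=C(/C)C[C@@H]2O[C@H]1[C@H]3[C@H](C(C)=C)C[C@@H](C)C(OCC)=C23 | intermediate
33 | C3 ketone (1S,2S,9S,12R,14R) | O=C1CC/C=C(/C)C[C@@H]2O[C@H]1[C@H]3[C@H](C(C)=C)C[C@@H](C)C(OCC)=C23 | intermediate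
34 | methylmagnesium chloride | C[Mg]Cl | starting material
35 | C3 tertiary alcohol, enol ether (1S,2S,3S,9S,12R,14R) | C[C@]1(O)CC/C=C(/C)C[C@@H]2O[C@H]1[C@H]3[C@H](C(C)=C)C[C@@H](C)C(OCC)=C23 | intermediate
36 | C11 ketone (1S,2S,3S,9S,10R,12R,14R) | C[C@]1(O)CC/C=C(/C)C[C@@H]2O[C@H]1[C@H]3[C@H](C(C)=C)C[C@@H](C)C(=O)[C@@H]23 | intermediate
37 | C11 alcohol (1S,2S,3S,9S,10S,11R,12R,14R) | C[C@]1(O)CC/C=C(/C)C[C@@H]2O[C@H]1[C@H]3[C@H](C(C)=C)C[C@@H](C)[C@@H](O)[C@@H]23 | intermediate
38 | butanoic anhydride | CCCC(=O)OC(=O)CCC | starting material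
39 | C11 butanoate (1S,2S,3S,9S,10R,11R,12R,14R) | C[C@]1(O)CC/C=C(/C)C[C@@H]2O[C@H]1[C@H]3[C@H](C(C)=C)C[C@@H](C)[C@@H](OC(=O)CCC)[C@@H]23 | intermediate
40 | hydrogen peroxide | OO | starting material
41 | C16 primary alcohol (1S,2S,3S,9S,10R,11R,12R,14S,15R) | C[C@]1(O)CC/C=C(/C)C[C@@H]2O[C@H]1[C@H]3[C@H]([C@@H](C)CO)C[C@@H](C)[C@@H](OC(=O)CCC)[C@@H]23 | intermediate
42 | 4-deoxyasbestinin C (1S,2S,3S,9S,10R,11R,12R,14S,15R) | CCCC(=O)O[C@H]1[C@@H]2[C@@H]3[C@@H](C[C@H]1C)[C@@H](C)CO[C@@]1(C)CC/C=C(/C)C[C@@H]2O[C@@H]31 | target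

## Summary

Total steps: 25. Longest linear sequence: 23 (steps 1–12 and 15–25; steps 13–14 are a two-step side branch to stannane 26).

Three steps most likely to fail:

1. **Step 10 (proposed Au-catalysed oxidation/oxonium ylide/[2,3] ring expansion).** Risks are over-oxidation of the gold carbene, [1,2]-shift or ionisation pathways, and a poor Z/E ratio. Fallback (known chemistry): from ester 13, saponify, activate as the mixed anhydride (i-BuOCOCl, Et3N) and treat with CH2N2 to give the diazoketone. Then run the established Cu(hfacac)2-catalysed carbenoid/oxonium ylide [2,3] rearrangement (CH2Cl2, reflux) to the same Z/E mixture 18 and continue from step 11.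

2. **Step 16 (Diels–Alder of the C12-methyl diene, with C12 carried through step 21).** Risks are low reactivity of the more substituted diene, eroded regioselectivity, and C12 epimerisation during enol ether hydrolysis. Fallback: couple 21 with commercial tributyl(1-ethoxyvinyl)stannane, run the Diels–Alder on the parent diene, and introduce the C12 methyl later by kinetic enolate alkylation of the C11 ketone (LDA, MeI) followed by base equilibration, so that C12 is set by alkylation and not by cycloaddition.

3. **Step 24 (substrate-controlled hydroboration at C15).** The risk is low facial selectivity at the isopropenyl group. Fallback: set C15 by catalyst control from a carboxyl precursor. Convert methyl ketone 29 to its kinetic enol triflate, carry out Pd-catalysed carbonylation to the 2-substituted acrylate, hydrolyse, perform Ru–BINAP asymmetric hydrogenation of the acrylic acid, reduce CO2H to the C16 alcohol, and close the oxepane as in step 25.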